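Conventions: TBS = tert-butyldimethylsilyl, TBSO = its aryl ether. Ring A is the dihydrofuran (O1, C2, C3, C3a, C7a), ring B the fused 2-pyranone (C3a, C4, O5, C6, C7, C7a), ring C the pendant 4-hydroxy-2-pyranone (primed atoms). The two stereocentres are read from the structure as 2S,3S (trans).

## The problem

The target is a 2,3-dihydro-4H-furo[3,2-c]pyran-4-one in which ring A is fused through C3a–C7a to ring B. C2 carries a 3,4-dihydroxyphenyl group, C3 is bonded to C6' of ring C, and C6 carries an (E)-4-hydroxystyryl group. C2 and C3 are the only stereocentres, so absolute control must come from a reagent or auxiliary; the trans arrangement is also the thermodynamically preferred one. Both centres are labile in principle: C3–H is alpha to a carbonyl in every useful precursor, and C2–O1 is a benzylic, para-oxygenated vinylogous ester bond that can ionise under acid. At every stage at least one of the two must therefore stay untouched. The catechol, the two pyranones (ring opening by hydroxide, and ambident reactivity through the 4-oxygen or the carbonyl oxygen) and the styryl alkene rule out hydrogenolysis, aqueous base and strong Lewis acids late in the route. The enabling feature is that O1 is bonded to C7a, which is C4 of ring B and the beta carbon of a vinylogous carbonate; in a 4-methoxy-2-pyranone this carbon exchanges its alkoxy group by addition–elimination. Ring A can thus be closed by the C2 oxygen acting as nucleophile, which leaves the C2–O and C3–H bonds alone and reduces the stereochemical problem to an acyclic syn-aldol.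

## Retrosynthesis

**Silyl ethers (27 ⇒ 26).** The last operation cleaves the three aryl O–Si bonds of 26. Fluoride is chosen because the finished molecule offers acid a way to ionise C2–O1 and offers hydrogen a styryl alkene. Acetal protection would need protic acid at the end and would sit badly with the acid of steps 6 and 11; benzyl ethers would need hydrogenolysis or a boron halide with a cation trap. The forward step must be buffered so that the catecholate is never exposed.

**Ring C (26 ⇒ 24 ⇒ 21 + 22).** The lactone bond O1'–C2' is cut to acylketene 25, the thermolysis product of keto-dioxinone 24. The C5'–C6' bond of 24 is then cut to the N-methoxy-N-methylamide 21 and dioxinone 22. Building ring C last keeps its acidic, chelating, ambident hydroxypyranone out of every earlier step. The forward acylation must add once to the amide without deprotonating C3; the ring closure itself is neutral.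

**Ring A (21 ⇒ 19).** The O1–C7a bond is cut. Cutting O1–C2 instead would make C2 a reacting centre and would let either oxygen of ring B close the ring. The chosen cut uses the carbinol oxygen as nucleophile and the methoxy-bearing carbon as the only electrophile, so neither stereocentre reacts. Precursor 19 is acyclic, and its syn arrangement corresponds to trans in the ring. The forward reaction must displace methoxide faster than the benzylic carbinol ionises or the aldol reverts.

**Aldol (19 ⇒ 18 ⇒ 13 + 15).** Amide 19 comes from imide 18 by auxiliary exchange, and 18 is cut at the bond that becomes C2–C3 into imide 13 and aldehyde 15. This single C–C bond joins both stereocentres, and the boron enolate of an N-arylacetyl oxazolidinone sets a syn pair with known absolute sense; the (S)-auxiliary 11 leads to the 2S,3S adduct. The forward step needs clean Z-enolisation next to the pyranone carbonyl and a work-up that avoids retro-aldol.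

**Side chain on ring B (13 ⇒ 10 + 11; 10 ⇒ 9 ⇒ 8).** The N-acyl bond is cut to acid 10 and auxiliary 11. Acid 10 is the tert-butyl ester 9 minus its ester group, and the bond from pyranone C3 to the methylene of 9 is cut to iodide 8 and a commercial zinc ester enolate. Cross-coupling is preferred to building the pyranone around the chain because 8 arises by direct iodination of the most nucleophilic carbon of ring B. The tert-butyl ester is chosen because its removal needs no hydroxide, which neither ring B nor an aryl silyl ether would survive.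

**Styryl unit (8 ⇒ 7 ⇒ 5 ⇒ 3 + 2).** The C–I bond is cut, then the alkene is cut by way of alcohol 5 to methylpyranone 3 and aldehyde 2. The strongly basic condensation at the 6-methyl group is placed before any stereocentre or acidic methylene exists. An amide base replaces an alkoxide in methanol so that the aryl silyl ether survives. Aldehydes 2 and 15 are the silyl ethers of 1 and 14.

## Roads not taken

**Alternative 1:** Ring contraction of a flavanone-type precursor with trivalent iodine; the cut is C3–C3a.
- Forward step: PhI(OAc)2 and H2SO4 in trimethyl orthoformate convert the pyrano-fused dione A2 into its enol ether and iodinate C3. Ring-B carbon C3a then migrates from the ketal carbon to C3 and gives the trans ester A1.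
- Merits: A2 should be reachable in very few condensation steps, the migration delivers trans directly, and the ester is ready for ring C. In step count this road is clearly shorter than the chosen one.
- Weak points: the C2 centre of A2 is set by a reversible oxa-Michael closure, so a single enantiomer is hard to obtain and keep, and the contraction only transfers what it is given. The styryl unit must then be condensed onto the 6-methyl group of A1 with strong base, in the presence of an acidic C3–H and base-labile pivalates. The medium is strongly acidic and oxidising toward an oxygenated arene.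
- Comparison: the chosen plan is longer, but it controls absolute configuration through the aldol and installs the styryl unit before any stereocentre exists.

**Alternative 2:** Cloke–Wilson ring expansion of a spirocyclopropane; the cut is O1–C2.
- Forward step: Sc(OTf)3 opens the bond between the spiro carbon and the aryl-bearing carbon of A4, and the C7a ketone oxygen captures the benzylic cation to give A3, the tris-methoxymethyl ether of the target.
- Merits: ring C is already in place, so only deprotection remains. The endgame is shorter than in the chosen plan, and the step is an isomerisation.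
- Weak points: the cation erases the configuration at C2, so everything rests on C3 of A4, and an enantioselective route to such a densely substituted cyclopropane bearing a free hydroxypyranone is an open problem. Two carbonyl oxygens flank the spiro carbon, so capture by the lactone oxygen would give the linear 4-pyranone isomer. Sc(OTf)3 must also coexist with three acetal ethers and a chelating hydroxypyranone.
- Comparison: the chosen plan closes the same ring from the other side, so C2 keeps its configuration by design and only one carbon carries a leaving group. It pays for this with three steps after ring closure.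

**Alternative 3:** Rhodium carbenoid insertion into a benzylic C–H bond; the cut is C2–C3.
- Forward step: Rh2(PTTL)4, as whichever enantiomer leads to the 2S product, converts diazoester A6 into a carbenoid at C3 that inserts into the benzylic C–H of the 4-O-benzyl ether and gives ester A5.
- Merits: catalytic asymmetric induction, both centres and the C–C bond in one step, and no auxiliary to attach and remove. In step and atom economy this road is better than the chosen one.
- Weak points: the carbenoid sits between the lactone carbonyl oxygen (carbonyl ylide) and the ether oxygen (oxonium ylide and benzyl shift), and the styryl alkene is a cyclopropanation partner. The kinetic insertion product of this class is usually cis, so epimerisation at C3 would follow. Induction on a heteroaryl diazoacetate with two ortho substituents cannot be predicted, and A5 still needs ring C.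
- Comparison: the chosen plan sets against this a boron aldol of predictable sense and no intermediate that can engage the alkene.

Key step: step 11

## Route

Step 1
Reactants: 1 4-hydroxybenzaldehyde
Product: 2 4-[(tert-butyldimethylsilyl)oxy]benzaldehyde
Conditions: TBSCl, imidazole, DMF, rt
Reagents that add atoms: tert-butyldimethylsilyl chloride, CC(C)(C)[Si](C)(C)Cl
Why: Phenol silylation; the aryl silyl ether tolerates the acids of steps 4, 6 and 11 and the enolate chemistry, and is removed by fluoride at the end.

Step 2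
Reactants: 3 4-methoxy-6-methyl-2H-pyran-2-one; 2 4-[(tert-butyldimethylsilyl)oxy]benzaldehyde
Product: 5 rac-6-{2-hydroxy-2-[4-(TBSO)phenyl]ethyl}-4-methoxy-2H-pyran-2-one, via lithium dienolate 4 (not isolated)
Conditions: LiN(SiMe3)2, THF, −78 °C; then 2, −78 °C; aq NH4Cl
Reagents that add atoms: none
Why: Vinylogous aldol addition: the amide base removes a proton from the 6-methyl group, which is vinylogous to the lactone carbonyl, and the dienolate adds through its exocyclic carbon to the non-enolisable aldehyde. The carbinol centre is racemic and is removed in step 3; an amide base is used because alkoxide in methanol would cleave the aryl silyl ether.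

Step 3
Reactants: 5 rac-6-{2-hydroxy-2-[4-(TBSO)phenyl]ethyl}-4-methoxy-2H-pyran-2-one
Product: 7 4-methoxy-6-[(E)-4-(TBSO)styryl]-2H-pyran-2-one, via methanesulfonate 6 (not isolated)
Conditions: MsCl, Et3N (excess), CH2Cl2, 0 °C → rt
Reagents that add atoms: none
Why: Mesylation followed by E1cB elimination of the proton vinylogous to the lactone carbonyl; the fully conjugated E-alkene is the thermodynamic product.

Step 4
Reactants: 7 4-methoxy-6-[(E)-4-(TBSO)styryl]-2H-pyran-2-one
Product: 8 3-iodo-4-methoxy-6-[(E)-4-(TBSO)styryl]-2H-pyran-2-one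
Conditions: NIS, CF3CO2H (cat.), MeCN, 0 °C → rt, dark
Reagents that add atoms: N-iodosuccinimide, O=C1CCC(=O)N1I
Why: Electrophilic iodination at C3, the enol-ether beta carbon and the most electron-rich position of the push–pull pyranone. The styryl alkene is deactivated by conjugation with the ring.

Step 5
Reactants: 8 3-iodo-4-methoxy-6-[(E)-4-(TBSO)styryl]-2H-pyran-2-one
Product: 9 tert-butyl 2-{4-methoxy-2-oxo-6-[(E)-4-(TBSO)styryl]-2H-pyran-3-yl}acetate
Conditions: BrZnCH2CO2t-Bu, Pd2(dba)3 (cat.), XPhos (cat.), THF, 50 °C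
Reagents that add atoms: (2-tert-butoxy-2-oxoethyl)zinc bromide, CC(C)(C)OC(=O)C[Zn]Br
Why: Negishi-type coupling of a Reformatsky reagent (palladium-catalysed alpha-arylation of a zinc ester enolate) at the C–I bond. The zinc enolate is too mild to attack the lactone or the silyl ether, and the bulky ester suppresses self-condensation.

Step 6
Reactants: 9 tert-butyl 2-{4-methoxy-2-oxo-6-[(E)-4-(TBSO)styryl]-2H-pyran-3-yl}acetate
Product: 10 2-{4-methoxy-2-oxo-6-[(E)-4-(TBSO)styryl]-2H-pyran-3-yl}acetic acid
Conditions: CF3CO2H, CH2Cl2, 0 °C → rt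
Reagents that add atoms: none
Why: Acidolysis of the tert-butyl ester with loss of isobutene; anhydrous acid leaves the aryl silyl ether and the vinylogous carbonate intact, whereas hydroxide would attack both.

Step 7
Reactants: 10 2-{4-methoxy-2-oxo-6-[(E)-4-(TBSO)styryl]-2H-pyran-3-yl}acetic acid; 11 (S)-4-benzyl-2-oxazolidinone
Product: 13 (S)-4-benzyl-3-(2-{4-methoxy-2-oxo-6-[(E)-4-(TBSO)styryl]-2H-pyran-3-yl}acetyl)oxazolidin-2-one, via pivalic mixed anhydride 12 (not isolated)
Conditions: t-BuCOCl, Et3N, THF, −20 °C; then 11, LiCl, rt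
Reagents that add atoms: none
Why: N-acylation through the mixed pivalic anhydride under Et3N/LiCl, which avoids an alkyllithium; the hindered pivaloyl carbonyl directs attack to the arylacetyl carbonyl.

Step 8
Reactants: 14 3,4-dihydroxybenzaldehyde
Product: 15 3,4-bis[(tert-butyldimethylsilyl)oxy]benzaldehyde
Conditions: TBSCl, imidazole, DMF, rt
Reagents that add atoms: tert-butyldimethylsilyl chloride, CC(C)(C)[Si](C)(C)Cl
Why: Double phenol silylation, as in step 1; the catechol stays masked until the last step.

Step 9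
Reactants: 13 (S)-4-benzyl-3-(2-{4-methoxy-2-oxo-6-[(E)-4-(TBSO)styryl]-2H-pyran-3-yl}acetyl)oxazolidin-2-one; 15 3,4-bis[(tert-butyldimethylsilyl)oxy]benzaldehyde
Product: 18 (S)-4-benzyl-3-[(2S,3S)-3-[3,4-bis(TBSO)phenyl]-3-hydroxy-2-{4-methoxy-2-oxo-6-[(E)-4-(TBSO)styryl]-2H-pyran-3-yl}propanoyl]oxazolidin-2-one, via boron enolate 16 (not isolated), via boron aldolate 17 (not isolated)
Conditions: n-Bu2BOTf, i-Pr2NEt, CH2Cl2, −78 → 0 °C; then 15, −78 → 0 °C; pH 7 buffer (NaH2PO4/Na2HPO4), MeOH, H2O2, 0 °C
Reagents that add atoms: none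
Why: Evans syn-aldol: soft enolisation gives the Z-boron enolate, which reacts with the aldehyde through a chair Zimmerman–Traxler transition state. The benzyl group of the dipole-opposed auxiliary shields one enolate face, so both stereocentres are set here as the 2S,3S syn pair; the neutral work-up avoids retro-aldol.

Step 10
Reactants: 18 (S)-4-benzyl-3-[(2S,3S)-3-[3,4-bis(TBSO)phenyl]-3-hydroxy-2-{4-methoxy-2-oxo-6-[(E)-4-(TBSO)styryl]-2H-pyran-3-yl}propanoyl]oxazolidin-2-one
Product: 19 (2S,3S)-3-[3,4-bis(TBSO)phenyl]-3-hydroxy-N-methoxy-2-{4-methoxy-2-oxo-6-[(E)-4-(TBSO)styryl]-2H-pyran-3-yl}-N-methylpropanamide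
Conditions: MeONHMe·HCl, AlMe3, CH2Cl2, −20 → 0 °C; aq potassium sodium tartrate
Reagents that add atoms: N,O-dimethylhydroxylamine hydrochloride, CNOC.Cl
Why: Weinreb transamination: the aluminium amide is delivered to the exocyclic imide carbonyl by the aluminium alkoxide of the free beta-hydroxyl, which makes the exchange fast at low temperature and keeps it away from ring B. The amide is less prone than the imide to retro-aldol and enolisation and is the acyl donor for step 12.

Step 11
Reactants: 19 (2S,3S)-3-[3,4-bis(TBSO)phenyl]-3-hydroxy-N-methoxy-2-{4-methoxy-2-oxo-6-[(E)-4-(TBSO)styryl]-2H-pyran-3-yl}-N-methylpropanamide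
Product: 21 (2S,3S)-2-[3,4-bis(TBSO)phenyl]-N-methoxy-N-methyl-4-oxo-6-[(E)-4-(TBSO)styryl]-2,3-dihydro-4H-furo[3,2-c]pyran-3-carboxamide, via 7a-methoxy adduct 20 (not isolated)
Conditions: CSA (10 mol %), 4 Å MS, toluene, 40 °C
Reagents that add atoms: none
Why: Camphorsulfonic acid protonates (or hydrogen-bonds to) the lactone carbonyl of ring B, which gives the C7a–OMe bond oxocarbenium character; the carbinol oxygen adds to C7a to give tetrahedral adduct 20, a proton moves to the methoxy oxygen, and loss of methanol (taken up by the sieves) restores the pyranone. The closest known reaction type is the acid-catalysed vinylogous transesterification (addition–elimination) of 4-alkoxy-2-pyranones, 4-alkoxycoumarins and 4-alkoxy-2-quinolones by a tethered alcohol. Ring A closes as a five-membered ring on a trigonal carbon: counted on the C7a=O+Me bond of the activated pyranone it is 5-exo-trig, whereas on the neutral pyranone the C3a=C7a bond would lie inside the new ring (5-endo-trig), which is why acid activation is preferred to alkoxide attack. No stereocentre is created and no bond to C2 or C3 is broken: the carbinol oxygen is the nucleophile, so C2 keeps its aldol configuration, C3 is not enolised by weak acid, and the syn adduct maps onto the trans ring. The step needs chemoselectivity among substitution at C7a by the carbinol oxygen, ionisation of the benzylic C–OH bond (dehydration, or capture by the lactone carbonyl oxygen toward the linear furo[2,3-b]pyran-4-one), and attack on C7a by the amide carbonyl oxygen. The substrate favours the first through the five-atom tether that holds the hydroxyl over C7a and through the two electron-withdrawing groups on the neighbouring carbon, which retard ionisation; weak acid, a non-polar solvent and moderate temperature support this, and the amide keeps retro-aldol slow.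

Step 12
Reactants: 21 (2S,3S)-2-[3,4-bis(TBSO)phenyl]-N-methoxy-N-methyl-4-oxo-6-[(E)-4-(TBSO)styryl]-2,3-dihydro-4H-furo[3,2-c]pyran-3-carboxamide; 22 2,2,6-trimethyl-4H-1,3-dioxin-4-one
Product: 24 (2S,3S)-2-[3,4-bis(TBSO)phenyl]-3-[2-(2,2-dimethyl-4-oxo-4H-1,3-dioxin-6-yl)acetyl]-6-[(E)-4-(TBSO)styryl]-2,3-dihydro-4H-furo[3,2-c]pyran-4-one, via lithium dienolate 23 (not isolated)
Conditions: 22 (excess), LiN(SiMe3)2 (slightly less than 22), THF, −78 °C; then 21, −78 → −40 °C; aq NH4Cl
Reagents that add atoms: none
Why: Claisen-type gamma-acylation of the dioxinone dienolate by the Weinreb amide; the chelated tetrahedral adduct stops the reaction at single addition and keeps the acidic product masked until work-up. The dienolate is a weak base and no free amide base is present, which limits deprotonation at C3; an epimerised C3 would return to the favoured trans arrangement.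

Step 13
Reactants: 24 (2S,3S)-2-[3,4-bis(TBSO)phenyl]-3-[2-(2,2-dimethyl-4-oxo-4H-1,3-dioxin-6-yl)acetyl]-6-[(E)-4-(TBSO)styryl]-2,3-dihydro-4H-furo[3,2-c]pyran-4-one
Product: 26 (2S,3S)-2-[3,4-bis(TBSO)phenyl]-3-(4-hydroxy-2-oxo-2H-pyran-6-yl)-6-[(E)-4-(TBSO)styryl]-2,3-dihydro-4H-furo[3,2-c]pyran-4-one, via acylketene 25 (not isolated)
Conditions: toluene, 110 °C
Reagents that add atoms: none
Why: Thermal retro-[4+2] of the dioxinone releases acetone and acylketene 25; the enolised C6' ketone oxygen adds to the ketene carbon and closes ring C as the 4-hydroxy-2-pyranone. The conditions are neutral, so neither stereocentre is at risk.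

Step 14
Reactants: 26 (2S,3S)-2-[3,4-bis(TBSO)phenyl]-3-(4-hydroxy-2-oxo-2H-pyran-6-yl)-6-[(E)-4-(TBSO)styryl]-2,3-dihydro-4H-furo[3,2-c]pyran-4-one
Product: 27 (2S,3S)-2-(3,4-dihydroxyphenyl)-3-(4-hydroxy-2-oxo-2H-pyran-6-yl)-6-[(E)-2-(4-hydroxyphenyl)ethenyl]-2,3-dihydro-4H-furo[3,2-c]pyran-4-one
Conditions: Bu4NF, AcOH, THF, 0 °C
Reagents that add atoms: none
Why: Fluoride cleaves the three aryl O–Si bonds; acetic acid keeps the phenols and the catechol protonated, so there is neither catecholate oxidation nor base at C3, and no acid strong enough to ionise C2–O1.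

## Compound list

1 | 4-hydroxybenzaldehyde | O=Cc1ccc(O)cc1 | starting material
2 | 4-[(tert-butyldimethylsilyl)oxy]benzaldehyde | O=Cc1ccc(O[Si](C)(C)C(C)(C)C)cc1 | intermediate
3 | 4-methoxy-6-methyl-2H-pyran-2-one | COc1cc(C)oc(=O)c1 | starting material
4 | 6-(lithiomethyl)-4-methoxy-2H-pyran-2-one, lithium dienolate of 3 (not isolated) | [Li]Cc1cc(OC)cc(=O)o1 | intermediate
5 | rac-6-{2-hydroxy-2-[4-(TBSO)phenyl]ethyl}-4-methoxy-2H-pyran-2-one | COc1cc(CC(O)c2ccc(O[Si](C)(C)C(C)(C)C)cc2)oc(=O)c1 | intermediate
6 | methanesulfonate of 5 (not isolated) | COc1cc(CC(OS(C)(=O)=O)c2ccc(O[Si](C)(C)C(C)(C)C)cc2)oc(=O)c1 | intermediate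
7 | 4-methoxy-6-[(E)-4-(TBSO)styryl]-2H-pyran-2-one | COc1cc(/C=C/c2ccc(O[Si](C)(C)C(C)(C)C)cc2)oc(=O)c1 | intermediate
8 | 3-iodo-4-methoxy-6-[(E)-4-(TBSO)styryl]-2H-pyran-2-one | COc1cc(/C=C/c2ccc(O[Si](C)(C)C(C)(C)C)cc2)oc(=O)c1I | intermediate
9 | tert-butyl 2-{4-methoxy-2-oxo-6-[(E)-4-(TBSO)styryl]-2H-pyran-3-yl}acetate | COc1cc(/C=C/c2ccc(O[Si](C)(C)C(C)(C)C)cc2)oc(=O)c1CC(=O)OC(C)(C)C | intermediate
10 | 2-{4-methoxy-2-oxo-6-[(E)-4-(TBSO)styryl]-2H-pyran-3-yl}acetic acid | COc1cc(/C=C/c2ccc(O[Si](C)(C)C(C)(C)C)cc2)oc(=O)c1CC(=O)O | intermediate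
11 | (S)-4-benzyl-2-oxazolidinone | O=C1N[C@@H](Cc2ccccc2)CO1 | starting material
12 | mixed anhydride of 10 with pivalic acid (not isolated) | COc1cc(/C=C/c2ccc(O[Si](C)(C)C(C)(C)C)cc2)oc(=O)c1CC(=O)OC(=O)C(C)(C)C | intermediate
13 | (S)-4-benzyl-3-(2-{4-methoxy-2-oxo-6-[(E)-4-(TBSO)styryl]-2H-pyran-3-yl}acetyl)oxazolidin-2-one | COc1cc(/C=C/c2ccc(O[Si](C)(C)C(C)(C)C)cc2)oc(=O)c1CC(=O)N1C(=O)OC[C@@H]1Cc1ccccc1 | intermediate
14 | 3,4-dihydroxybenzaldehyde | O=Cc1ccc(O)c(O)c1 | starting material
15 | 3,4-bis[(tert-butyldimethylsilyl)oxy]benzaldehyde | O=Cc1ccc(O[Si](C)(C)C(C)(C)C)c(O[Si](C)(C)C(C)(C)C)c1 | intermediate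
16 | (Z)-O-dibutylboryl enolate of 13 (not isolated) | CCCCB(CCCC)O/C(=C\c1c(OC)cc(/C=C/c2ccc(O[Si](C)(C)C(C)(C)C)cc2)oc1=O)N1C(=O)OC[C@@H]1Cc1ccccc1 | intermediate
17 | O-dibutylboryl aldolate of 18 (not isolated) | O=C(N1C(=O)OC[C@@H]1Cc1ccccc1)[C@@H](c1c(OC)cc(/C=C/c2ccc(O[Si](C)(C)C(C)(C)C)cc2)oc1=O)[C@H](OB(CCCC)CCCC)c1ccc(O[Si](C)(C)C(C)(C)C)c(O[Si](C)(C)C(C)(C)C)c1 | intermediate
18 | (S)-4-benzyl-3-[(2S,3S)-3-[3,4-bis(TBSO)phenyl]-3-hydroxy-2-{4-methoxy-2-oxo-6-[(E)-4-(TBSO)styryl]-2H-pyran-3-yl}propanoyl]oxazolidin-2-one | O=C(N1C(=O)OC[C@@H]1Cc1ccccc1)[C@@H](c1c(OC)cc(/C=C/c2ccc(O[Si](C)(C)C(C)(C)C)cc2)oc1=O)[C@H](O)c1ccc(O[Si](C)(C)C(C)(C)C)c(O[Si](C)(C)C(C)(C)C)c1 | intermediate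
19 | (2S,3S)-3-[3,4-bis(TBSO)phenyl]-3-hydroxy-N-methoxy-2-{4-methoxy-2-oxo-6-[(E)-4-(TBSO)styryl]-2H-pyran-3-yl}-N-methylpropanamide | CON(C)C(=O)[C@@H](c1c(OC)cc(/C=C/c2ccc(O[Si](C)(C)C(C)(C)C)cc2)oc1=O)[C@H](O)c1ccc(O[Si](C)(C)C(C)(C)C)c(O[Si](C)(C)C(C)(C)C)c1 | intermediate
20 | 7a-methoxy tetrahedral adduct, the 4-hydroxy-7a-methoxy-2,3-dihydro-7aH-furo[3,2-c]pyran-3-carboxamide formed from 19 (C2 and C3 as in 21; not isolated) | CON(C)C(=O)[C@H]1C2=C(O)OC(/C=C/c3ccc(O[Si](C)(C)C(C)(C)C)cc3)=CC2(OC)O[C@@H]1c1ccc(O[Si](C)(C)C(C)(C)C)c(O[Si](C)(C)C(C)(C)C)c1 | intermediate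
21 | (2S,3S)-2-[3,4-bis(TBSO)phenyl]-N-methoxy-N-methyl-4-oxo-6-[(E)-4-(TBSO)styryl]-2,3-dihydro-4H-furo[3,2-c]pyran-3-carboxamide | CON(C)C(=O)[C@H]1c2c(cc(/C=C/c3ccc(O[Si](C)(C)C(C)(C)C)cc3)oc2=O)O[C@@H]1c1ccc(O[Si](C)(C)C(C)(C)C)c(O[Si](C)(C)C(C)(C)C)c1 | intermediate
22 | 2,2,6-trimethyl-4H-1,3-dioxin-4-one | CC1=CC(=O)OC(C)(C)O1 | starting material
23 | lithium dienolate of 22 (not isolated) | C=C1C=C(O[Li])OC(C)(C)O1 | intermediate
24 | (2S,3S)-2-[3,4-bis(TBSO)phenyl]-3-[2-(2,2-dimethyl-4-oxo-4H-1,3-dioxin-6-yl)acetyl]-6-[(E)-4-(TBSO)styryl]-2,3-dihydro-4H-furo[3,2-c]pyran-4-one | O=C(CC1=CC(=O)OC(C)(C)O1)[C@H]1c2c(cc(/C=C/c3ccc(O[Si](C)(C)C(C)(C)C)cc3)oc2=O)O[C@@H]1c1ccc(O[Si](C)(C)C(C)(C)C)c(O[Si](C)(C)C(C)(C)C)c1 | intermediate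
25 | acylketene from 24, the 3-(3,5-dioxopent-4-enoyl) compound (not isolated) | O=C=CC(=O)CC(=O)[C@H]1c2c(cc(/C=C/c3ccc(O[Si](C)(C)C(C)(C)C)cc3)oc2=O)O[C@@H]1c1ccc(O[Si](C)(C)C(C)(C)C)c(O[Si](C)(C)C(C)(C)C)c1 | intermediate
26 | (2S,3S)-2-[3,4-bis(TBSO)phenyl]-3-(4-hydroxy-2-oxo-2H-pyran-6-yl)-6-[(E)-4-(TBSO)styryl]-2,3-dihydro-4H-furo[3,2-c]pyran-4-one | O=c1cc(O)cc([C@H]2c3c(cc(/C=C/c4ccc(O[Si](C)(C)C(C)(C)C)cc4)oc3=O)O[C@@H]2c2ccc(O[Si](C)(C)C(C)(C)C)c(O[Si](C)(C)C(C)(C)C)c2)o1 | intermediate
27 | (2S,3S)-2-(3,4-dihydroxyphenyl)-3-(4-hydroxy-2-oxo-2H-pyran-6-yl)-6-[(E)-2-(4-hydroxyphenyl)ethenyl]-2,3-dihydro-4H-furo[3,2-c]pyran-4-one | O=c1cc(O)cc([C@H]2c3c(cc(/C=C/c4ccc(O)cc4)oc3=O)O[C@@H]2c2ccc(O)c(O)c2)o1 | target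

## Step count and least certain steps

Total: 14 steps. Longest linear sequence: 13 steps (steps 1–7 and 9–14; step 8 is the one-step side branch).

**Step 11 (key step).**
- What may go wrong: displacement of methoxide by the neutral hydroxyl may be slow. The amide carbonyl oxygen, also five atoms from C7a, could then capture that carbon, which would end in an aminofuran with loss of C3–H. Acid-promoted ionisation of the electron-rich benzylic carbinol could also take over, giving dehydration or closure through the lactone carbonyl oxygen. A related exposure lies one step earlier, where the aluminium amide of step 10 could attack ring B.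
- Fallback (sets out from 18, returns at 24): close the ring on the imide, whose exocyclic carbonyl oxygen is a far poorer nucleophile. Imide 18 is treated with CSA and 4 Å MS in toluene and should give the ring-closed N-acyloxazolidinone F1. F1 is then used directly as the acyl donor toward lithium dienolate 23 (from 22 and LiN(SiMe3)2, THF, −78 °C), a Claisen-type displacement of the auxiliary that releases 11 and returns to the route at 24. Compounds 19 and 21 and the aluminium amide are bypassed. The ionisation leak itself is addressed inside the step by weaker acid and lower temperature.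

**Step 12.**
- What may go wrong: proton transfer from C3 to the dienolate instead of addition to the hindered amide. This would return epimerised amide or, through beta-elimination of O1, open ring A.
- Fallback (sets out from 21, returns at 24): avoid basic carbon nucleophiles. Amide 21 is reduced with i-Bu2AlH (THF, −78 °C) to the C3 carbaldehyde F2. Dioxinone 22 is converted with LiN(SiMe3)2 and TMSCl into its trimethylsilyl dienol ether F3. A vinylogous Mukaiyama aldol addition of F3 to F2 (BF3·OEt2, CH2Cl2, −78 °C) gives the delta-hydroxy dioxinone F4 as a mixture of carbinol epimers. Oxidation with Dess–Martin periodinane returns to the route at 24.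

**Step 9.**
- What may go wrong: incomplete or unselective enolisation, through coordination of boron to the pyranone carbonyl and hindrance by the two ortho substituents of the pyranonyl group, and retro-aldol during work-up.
- Fallback (sets out from 10, returns at 19): change the enolate metal and the auxiliary. Acid 10 is coupled (EDC·HCl, DMAP) with commercial (S)-4-benzyl-1,3-thiazolidine-2-thione to the N-acyl thiazolidinethione F5. Its titanium enolate (TiCl4 with two equivalents of amine base, the stoichiometry that gives the same syn sense as the boron enolate) adds to 15 to give the syn adduct F6. The thiazolidinethione is displaced by MeONHMe·HCl and imidazole at room temperature, without aluminium reagents, and the route is rejoined at 19.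

**Step 5.**
- What may go wrong: slow transmetalation and reductive elimination at the doubly ortho-substituted C3, so that protodeiodination wins.
- Fallback (sets out from 8, returns at 10): use a softer, doubly stabilised nucleophile. Iodide 8 is coupled with the sodium enolate of di-tert-butyl malonate (NaH, Pd(OAc)2, P(t-Bu)3, THF, 70 °C) to the pyranonyl malonate F7. Treatment with CF3CO2H followed by gentle warming in toluene removes both esters and one carboxyl group and returns to the route at 10.

## Further compounds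

F1 | step 11 | (S)-4-benzyl-3-{[(2S,3S)-2-[3,4-bis(TBSO)phenyl]-4-oxo-6-[(E)-4-(TBSO)styryl]-2,3-dihydro-4H-furo[3,2-c]pyran-3-yl]carbonyl}oxazolidin-2-one | O=C(N1C(=O)OC[C@@H]1Cc1ccccc1)[C@H]1c2c(cc(/C=C/c3ccc(O[Si](C)(C)C(C)(C)C)cc3)oc2=O)O[C@@H]1c1ccc(O[Si](C)(C)C(C)(C)C)c(O[Si](C)(C)C(C)(C)C)c1
F2 | step 12 | (2S,3S)-2-[3,4-bis(TBSO)phenyl]-4-oxo-6-[(E)-4-(TBSO)styryl]-2,3-dihydro-4H-furo[3,2-c]pyran-3-carbaldehyde | O=C[C@H]1c2c(cc(/C=C/c3ccc(O[Si](C)(C)C(C)(C)C)cc3)oc2=O)O[C@@H]1c1ccc(O[Si](C)(C)C(C)(C)C)c(O[Si](C)(C)C(C)(C)C)c1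
F3 | step 12 | 2,2-dimethyl-6-methylene-4-(trimethylsilyloxy)-6H-1,3-dioxine, the trimethylsilyl dienol ether of 22 | C=C1C=C(O[Si](C)(C)C)OC(C)(C)O1
F4 | step 12 | alcohol corresponding to ketone 24, 3-[2-(2,2-dimethyl-4-oxo-4H-1,3-dioxin-6-yl)-1-hydroxyethyl] compound (ring centres as in 24, carbinol as a mixture of epimers) | OC(CC1=CC(=O)OC(C)(C)O1)[C@H]1c2c(cc(/C=C/c3ccc(O[Si](C)(C)C(C)(C)C)cc3)oc2=O)O[C@@H]1c1ccc(O[Si](C)(C)C(C)(C)C)c(O[Si](C)(C)C(C)(C)C)c1
F5 | step 9 | (S)-4-benzyl-3-(2-{4-methoxy-2-oxo-6-[(E)-4-(TBSO)styryl]-2H-pyran-3-yl}acetyl)-1,3-thiazolidine-2-thione | COc1cc(/C=C/c2ccc(O[Si](C)(C)C(C)(C)C)cc2)oc(=O)c1CC(=O)N1C(=S)SC[C@@H]1Cc1ccccc1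
F6 | step 9 | (S)-4-benzyl-3-[(2S,3S)-3-[3,4-bis(TBSO)phenyl]-3-hydroxy-2-{4-methoxy-2-oxo-6-[(E)-4-(TBSO)styryl]-2H-pyran-3-yl}propanoyl]-1,3-thiazolidine-2-thione | O=C(N1C(=S)SC[C@@H]1Cc1ccccc1)[C@@H](c1c(OC)cc(/C=C/c2ccc(O[Si](C)(C)C(C)(C)C)cc2)oc1=O)[C@H](O)c1ccc(O[Si](C)(C)C(C)(C)C)c(O[Si](C)(C)C(C)(C)C)c1
F7 | step 5 | di-tert-butyl 2-{4-methoxy-2-oxo-6-[(E)-4-(TBSO)styryl]-2H-pyran-3-yl}malonate | COc1cc(/C=C/c2ccc(O[Si](C)(C)C(C)(C)C)cc2)oc(=O)c1C(C(=O)OC(C)(C)C)C(=O)OC(C)(C)C
A1 | alternative 1 | methyl (2S,3S)-2-[3,4-bis(pivaloyloxy)phenyl]-6-methyl-4-oxo-2,3-dihydro-4H-furo[3,2-c]pyran-3-carboxylate | COC(=O)[C@H]1c2c(cc(C)oc2=O)O[C@@H]1c1ccc(OC(=O)C(C)(C)C)c(OC(=O)C(C)(C)C)c1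
A2 | alternative 1 | (S)-2-[3,4-bis(pivaloyloxy)phenyl]-7-methyl-2,3-dihydro-4H,5H-pyrano[3,2-c]pyran-4,5-dione | O=C1C[C@@H](c2ccc(OC(=O)C(C)(C)C)c(OC(=O)C(C)(C)C)c2)Oc2cc(C)oc(=O)c21
A3 | alternative 2 | (2S,3S)-2-[3,4-bis(methoxymethoxy)phenyl]-3-(4-hydroxy-2-oxo-2H-pyran-6-yl)-6-[(E)-4-(methoxymethoxy)styryl]-2,3-dihydro-4H-furo[3,2-c]pyran-4-one | O=c1cc(O)cc([C@H]2c3c(cc(/C=C/c4ccc(OCOC)cc4)oc3=O)O[C@@H]2c2ccc(OCOC)c(OCOC)c2)o1
A4 | alternative 2 | trans-1-[3,4-bis(methoxymethoxy)phenyl]-2-(4-hydroxy-2-oxo-2H-pyran-6-yl)-6-[(E)-4-(methoxymethoxy)styryl]-5-oxaspiro[2.5]oct-6-ene-4,8-dione (spiro centre not specified) | O=c1cc(O)cc([C@@H]2[C@@H](c3ccc(OCOC)c(OCOC)c3)C24C(=O)C=C(/C=C/c3ccc(OCOC)cc3)OC4=O)o1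
A5 | alternative 3 | ethyl (2S,3S)-2-[3,4-bis(methoxymethoxy)phenyl]-6-[(E)-4-(methoxymethoxy)styryl]-4-oxo-2,3-dihydro-4H-furo[3,2-c]pyran-3-carboxylate | CCOC(=O)[C@H]1c2c(cc(/C=C/c3ccc(OCOC)cc3)oc2=O)O[C@@H]1c1ccc(OCOC)c(OCOC)c1
A6 | alternative 3 | ethyl 2-diazo-2-{4-[3,4-bis(methoxymethoxy)benzyloxy]-6-[(E)-4-(methoxymethoxy)styryl]-2-oxo-2H-pyran-3-yl}acetate | CCOC(=O)C(=[N+]=[N-])c1c(OCc2ccc(OCOC)c(OCOC)c2)cc(/C=C/c2ccc(OCOC)cc2)oc1=O
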